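The amber run is the early part of the blue run: each holds 0.0800 M starting material and 0.00240 M catalyst, so the blue question is where amber's curve comes to rest.

in all of them: catalyst 0.00240 M

| charge | starting material | target | time |
|---|---|---|---|
| amber | 0.0800 M |  |  |
| red | 0.0800 M | 0.0400 M |  |
| teal | 0.240 M |  |  |
| blue | 0.0800 M |  | 18 h |

- amber run (time / h: [target] / M): 0.64: 0.0132; 1.3: 0.0249; 1.9: 0.0332; 2.6: 0.0366; 3.2: 0.0403; 3.9: 0.0407; 4.5: 0.0426
- red run (time / h: [target] / M): 0.64: 0.0666; 1.3: 0.0809; 1.9: 0.0874; 2.6: 0.0921; 3.2: 0.0937; 3.9: 0.0937; 4.5: 0.0936
- teal run (time / h: [target] / M): 0.64: 0.0232; 1.3: 0.0453; 1.9: 0.0570; 2.6: 0.0642; 3.2: 0.0687; 3.9: 0.0700; 4.5: 0.0732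

(scatter of a reading: 8 × 10⁻⁴ M)

* how the opening rate goes with [starting material] round the charge of the amber run: the exponent of the rate at two percent of starting material gone to target (one fixed amount of target, the same in the runs compared)
* target in the blue run at 18 h, as a share of the starting material charged

- Overall: starting material -> target, with catalyst as catalyst.
- Constant volume, constant temperature.
- The analysis sees a species whether free or bound.
- An order is taken over about fifteen percent of the charge, up and down.

Target in amber flattens near 0.0426 M, and we can read the height of that stall by hand. Amber's readings at 1.3 h, 2.6 h and 3.9 h stand 1.30 h apart and rise by 0.0117 M, then by 0.00410 M. If each step takes the same share off the distance to the stall, the second rise over the first is the share that survives, 0.350. The rises still to come then sum to 0.00221 M, so this first estimate puts amber's stall at 0.0429 M, or 53.6% of the charge.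

The weak link is that ratio, because those readings stop short of the latest one and each rise carries a scatter of 0.00113 M. We reforge it from the readings at 1.9 h, 3.2 h and 4.5 h, whose rises are 0.00710 M and 0.00230 M. The gap ratio, the share of the distance to the stall that survives one step, is then 0.324. That leaves an estimated 0.00110 M to come after amber's last reading, and puts amber's stall at 0.0437 M. The blue run's 18 h lies 10.4 steps beyond that reading, so by this ratio hardly any of this gap remains. Our number for blue is 54.6%.

The forecast gives 56%, somewhat more than ours, and an order of 0.55, on this ground: “Blue should sit near amber's plateau plus a slight tail”.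

The flask gives 54.7% and 0.55, both within the margin of the forecast.

    catalyst + starting material ⇌ catalyst-substrate complex (1296 M⁻¹ h⁻¹, 85.32 h⁻¹)
    catalyst-substrate complex → target + catalyst (17.78 h⁻¹)
    2 starting material → homo dimer (5.976 M⁻¹ h⁻¹)
    starting material + target → 2 target (9.396 M⁻¹ h⁻¹)

The stall comes from the loss of starting material to homo dimer: with that step taken away, the blue run reaches 100% instead of 54.7%. The blue result lies 0.00118 M above amber's last reading, against the 0.00110 M from the gap ratio. In the teal run the same rule gives a ratio of 0.385 and a stall of 0.0760 M. From the teal reading at 1.9 h, it brings target to a quarter of the charge at 2.13 h, and the flask has 2.13 h.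

(The earlier runs and the new flask were generated by integration with constants of no real substance; scatter was added.)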